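**Plan**

Rings: A = benzo ring and C = pyranone ring of the chromanone, B = phenol ring on C2 of ring C, D = cyclohexene (C1 on ring B, C2=C3 with methyl on C3, C5 on ring E, C6 carrying the aroyl group), E = 2,4-dihydroxyphenyl, F = prenylated benzoyl ring.
Retrosynthesis: (a) remove five acetates; (b) cut the bond from ring B to C2 of ring C, giving para-substituted phenol 14 and chromone 2,3-epoxide 17; (c) open ring D by retro-Diels–Alder into chalcone 8 and diene 11; (d) cut the chalcone C=C (aldol) into 3 and 5.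
Enabling feature: C2 of ring C bears ring oxygen O1 and its neighbour C3 bears OH, so C2–C3 is the opened form of an epoxide on a chromone C2=C3 bond, an acetal-level electrophile at C2. Ring B is a phenol with OH ortho to the bond to be made, its para carbon blocked by ring D and its two ortho carbons equivalent.
Forward: rings E and F are joined as a chalcone; ring D is built on it by an exo asymmetric Diels–Alder reaction with the diene carrying ring B; the ring B phenol is unmasked; rings A/C are attached by opening 17 at C2 with an ortho carbon of ring B; deacetylation finishes.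
Stereochemistry: ring D from the Diels–Alder step (E-enone gives trans C5/C6, exo approach gives trans C1/C6, chiral boron complex gives the absolute sense); C3 of ring C from enantioselective epoxidation; C2 from anti opening of that epoxide.

Key step: step 14

Assumption: the facial sense of the two catalyst-controlled steps (9 and 13) is assigned by trial; the ligand and salen enantiomers that give 12 and 17, respectively, are meant.

**Step 1**
Reactants: 1 2',4'-dihydroxyacetophenone
Product: 2 1-[2,4-dihydroxy-3-(3-methylbut-2-enyl)phenyl]ethanone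
Conditions: prenyl bromide, KOH (10% aq), 0 °C to rt
Reagents that add atoms: prenyl bromide, CC(C)=CCBr
Why: Aqueous-base C-prenylation of the resorcinol dianion should occur at C3, the carbon between the two oxygens and the most nucleophilic ring position; O-prenyl and 5-prenyl isomers are removed by chromatography.

**Step 2**
Reactants: 2 1-[2,4-dihydroxy-3-(3-methylbut-2-enyl)phenyl]ethanone
Product: 3 1-[2-hydroxy-3-(3-methylbut-2-enyl)-4-(prop-2-enyloxy)phenyl]ethanone
Conditions: allyl bromide (1.05 equiv), K2CO3, acetone, reflux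
Reagents that add atoms: allyl bromide, C=CCBr
Why: Williamson etherification should touch only the 4-OH, because the 2-OH is held in a hydrogen bond to the acetyl group.

**Step 3**
Reactants: 4 2,4-dihydroxybenzaldehyde
Product: 5 2,4-bis(prop-2-enyloxy)benzaldehyde
Conditions: allyl bromide (2.5 equiv), K2CO3, DMF, 60 °C
Reagents that add atoms: allyl bromide, C=CCBr
Why: Williamson etherification of both phenols with excess halide removes the phenoxide deactivation of the aldehyde before the aldol step.

**Step 4**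
Reactants: 3 1-[2-hydroxy-3-(3-methylbut-2-enyl)-4-(prop-2-enyloxy)phenyl]ethanone; 5 2,4-bis(prop-2-enyloxy)benzaldehyde
Product: 6 (E)-3-[2,4-bis(prop-2-enyloxy)phenyl]-1-[2-hydroxy-3-(3-methylbut-2-enyl)-4-(prop-2-enyloxy)phenyl]prop-2-en-1-one
Conditions: KOH, EtOH/H2O, rt
Reagents that add atoms: none
Why: Claisen–Schmidt condensation with E1cB dehydration should give the E-enone; allyl ethers are stable to hydroxide and a free 2'-OH is tolerated in this reaction.

**Step 5**
Reactants: 6 tris(allyl) chalcone
Product: 7 morachalcone A, (E)-1-[2,4-dihydroxy-3-(3-methylbut-2-enyl)phenyl]-3-(2,4-dihydroxyphenyl)prop-2-en-1-one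
Conditions: Pd(PPh3)4 (zerovalent palladium, 5 mol%), K2CO3, MeOH, rt
Reagents that add atoms: none
Why: Palladium-catalysed deallylation (Tsuji–Trost type, π-allyl capture by methoxide) frees the phenols without acid, so the prenyl group cannot cyclise onto a flanking phenol and the 2-hydroxychalcone cannot close to a flavylium salt.

**Step 6**
Reactants: 7 morachalcone A
Product: 8 (E)-1-[4-acetoxy-2-hydroxy-3-(3-methylbut-2-enyl)phenyl]-3-(2,4-diacetoxyphenyl)prop-2-en-1-one
Conditions: Ac2O (3.3 equiv), pyridine, CH2Cl2, 0 °C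
Reagents that add atoms: acetic anhydride, CC(=O)OC(C)=O
Why: Selective acetylation should cap the three unchelated phenols and leave the hydrogen-bonded 2'-OH, which is needed for boron binding in step 9.

**Step 7**
Reactants: 9 (E)-4-(4-hydroxyphenyl)but-3-en-2-one
Product: 10 (E)-4-[4-(tert-butyldimethylsilyloxy)phenyl]but-3-en-2-one
Conditions: TBSCl, imidazole, DMF, rt
Reagents that add atoms: tert-butyldimethylsilyl chloride, CC(C)(C)[Si](C)(C)Cl
Why: Silylation gives ring B a protecting group that is orthogonal to the acetates used elsewhere.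

**Step 8**
Reactants: 10 (E)-4-[4-(tert-butyldimethylsilyloxy)phenyl]but-3-en-2-one
Product: 11 tert-butyldimethyl{4-[(1E)-3-methylbuta-1,3-dienyl]phenoxy}silane
Conditions: Ph3PCH3Br, NaN(SiMe3)2, THF, 0 °C to rt
Reagents that add atoms: methyltriphenylphosphonium bromide, C[P+](c1ccccc1)(c1ccccc1)c1ccccc1.[Br-]
Why: Wittig methylenation of the enone carbonyl (1,2-addition) should give the 1-aryl-3-methylbutadiene with the E styrenyl bond unchanged.

**Step 9**
Reactants: 8 triacetyl chalcone; 11 diene
Product: 12 4-[(1R,5S,6R)-6-[4-acetoxy-2-hydroxy-3-(3-methylbut-2-enyl)benzoyl]-5-(2,4-diacetoxyphenyl)-3-methylcyclohex-2-en-1-yl]phenyl tert-butyldimethylsilyl ether (all-trans, exo adduct)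
Conditions: VANOL [3,3'-diphenyl-2,2'-binaphthalene-1,1'-diol] (30 mol%, one enantiomer, chosen to give 12), BH3·THF (30 mol%), AcOH (30 mol%), 5 Å MS, THF, rt
Reagents that add atoms: none
Why: Chiral-boron-promoted asymmetric Diels–Alder reaction of a 2'-hydroxychalcone: boron binds the phenolate and carbonyl oxygens, lowering the LUMO while the biaryl diol shields one enone face; the diene CH2 terminus bonds to the enone β-carbon (ortho/para rule), the E-enone fixes trans C5/C6, the exo approach sets trans C1/C6, the ligand sets the absolute sense, and the endo isomer expected alongside is removed by chromatography.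

**Step 10**
Reactants: 12 exo adduct
Product: 13 4-[(1R,5S,6R)-6-[2,4-diacetoxy-3-(3-methylbut-2-enyl)benzoyl]-5-(2,4-diacetoxyphenyl)-3-methylcyclohex-2-en-1-yl]phenyl tert-butyldimethylsilyl ether
Conditions: Ac2O, Et3N, DMAP (cat.), CH2Cl2, rt
Reagents that add atoms: acetic anhydride, CC(=O)OC(C)=O
Why: DMAP-catalysed acetylation caps the chelated phenol next to the prenyl group, so the Lewis acid of step 14 cannot close a chroman ring and ring B will carry the only free phenol.

**Step 11**
Reactants: 13 tetraacetate silyl ether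
Product: 14 4-[(1R,5S,6R)-6-[2,4-diacetoxy-3-(3-methylbut-2-enyl)benzoyl]-5-(2,4-diacetoxyphenyl)-3-methylcyclohex-2-en-1-yl]phenol
Conditions: HF·pyridine, THF/pyridine, 0 °C
Reagents that add atoms: none
Why: Fluoride desilylation of the aryl silyl ether should leave the aryl acetates, the ketone and both alkenes untouched.

**Step 12**
Reactants: 15 7-hydroxychromone (7-hydroxy-4H-chromen-4-one)
Product: 16 7-acetoxychromone (4-oxo-4H-chromen-7-yl acetate)
Conditions: Ac2O, pyridine, CH2Cl2, 0 °C to rt
Reagents that add atoms: acetic anhydride, CC(=O)OC(C)=O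
Why: Acetylation masks the ring A phenol against oxidation in step 13 and matches the final global deprotection.

**Step 13**
Reactants: 16 7-acetoxychromone
Product: 17 (2R,3R)-7-acetoxy-2,3-epoxychroman-4-one (cis-fused oxirane on C2–C3)
Conditions: mCPBA, N-methylmorpholine N-oxide, N,N'-bis(3,5-di-tert-butylsalicylidene)-trans-1,2-cyclohexanediaminomanganese chloride (C36H52ClMnN2O2, trivalent manganese, 5 mol%, the enantiomer that gives the (2R,3R)-epoxide), CH2Cl2, −78 °C
Reagents that add atoms: 3-chloroperoxybenzoic acid, OOC(=O)c1cccc(Cl)c1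
Why: Jacobsen–Katsuki epoxidation of the cis-disubstituted enol-ether bond C2=C3 (oxo-manganese attack at nucleophilic C3, radical character at oxygen-bearing C2) should set both oxirane centres under catalyst control, and the anhydrous low-temperature variant keeps the acid- and water-labile epoxide intact.

**Step 14**
Reactants: 14 ring B phenol; 17 epoxychromanone
Product: 19 (2R,3R)-7-acetoxy-2-{5-[(1R,5S,6R)-6-[2,4-diacetoxy-3-(3-methylbut-2-enyl)benzoyl]-5-(2,4-diacetoxyphenyl)-3-methylcyclohex-2-en-1-yl]-2-hydroxyphenyl}-3-hydroxychroman-4-one, via O-aryl acetal 18 (not isolated)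
Conditions: Sc(OSO2CF3)3 (10 mol%), 4 Å MS, CH2Cl2, −40 °C, epoxide in slight excess added in portions, then 0 °C to rt
Reagents that add atoms: none
Why: Proposed new method: Sc(OSO2CF3)3 binds the oxirane oxygen of the epoxide, the C2–O bond (acetal carbon, assisted by the lone pair of O1; C3 is alpha to the ketone and cannot ionise) is opened by the only free phenol of the ring B partner from the face opposite the leaving oxygen to give the O-aryl acetal, and re-ionisation of this acetal to an oxocarbenium/scandium phenoxide ion pair lets an ortho carbon of ring B bond to C2, after which tautomerisation restores the phenol. The closest known reaction types are the Lewis-acid O-to-C rearrangement of aryl glycosides to ortho-hydroxyaryl C-glycosides (Fries-type) and the opening of 1,2-anhydro sugars by phenols; neither has been shown on a chromone 2,3-epoxide. No ring is closed (the oxirane opens and ring C is kept), so no mode of ring closure applies. C3 keeps the R configuration set in step 13 because its C–O bond is never broken, and C2 becomes R because the aryl group enters trans to the C3 oxygen: anti opening, return of the phenoxide to the face it left, shielding of the other face by the scandium alkoxide on C3, and the greater stability of the trans (diequatorial) isomer all point the same way. The step needs site selectivity for ring B over rings A, E, F and the two alkenes, C- over O-arylation, and capture of the cation before it loses H3 to give a 3-hydroxychromone; these should be secured by ring B holding the only free phenol (para carbon blocked by ring D, both ortho carbons equivalent, all other rings deactivated as acetates), by the reversibility of O-arylation against the irreversible C–C bond, and by low temperature, absence of base and portionwise addition of the epoxide.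

**Step 15**
Reactants: 19 pentaacetate
Product: 20 (2R,3R)-2-{5-[(1R,5S,6R)-6-[2,4-dihydroxy-3-(3-methylbut-2-enyl)benzoyl]-5-(2,4-dihydroxyphenyl)-3-methylcyclohex-2-en-1-yl]-2-hydroxyphenyl}-3,7-dihydroxychroman-4-one (target)
Conditions: K2CO3 (cat.), MeOH/THF, 0 °C, argon; then AcOH
Reagents that add atoms: none
Why: Zemplén-type methanolysis of the five aryl acetates under mild carbonate, cold and without air, should avoid ring C opening (C2/C3 epimerisation) and oxidation to the flavonol; the all-trans ring D is not at risk from enolisation at C6.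

**Compound list**

1 | 2',4'-dihydroxyacetophenone | CC(=O)c1ccc(O)cc1O | starting material
2 | 1-[2,4-dihydroxy-3-(3-methylbut-2-enyl)phenyl]ethanone | CC(=O)c1ccc(O)c(CC=C(C)C)c1O | intermediate
3 | 1-[2-hydroxy-3-(3-methylbut-2-enyl)-4-(prop-2-enyloxy)phenyl]ethanone | CC(=O)c1ccc(OCC=C)c(CC=C(C)C)c1O | intermediate
4 | 2,4-dihydroxybenzaldehyde | O=Cc1ccc(O)cc1O | starting material
5 | 2,4-bis(prop-2-enyloxy)benzaldehyde | O=Cc1ccc(OCC=C)cc1OCC=C | intermediate
6 | (E)-3-[2,4-bis(prop-2-enyloxy)phenyl]-1-[2-hydroxy-3-(3-methylbut-2-enyl)-4-(prop-2-enyloxy)phenyl]prop-2-en-1-one | CC(C)=CCc1c(OCC=C)ccc(C(=O)/C=C/c2ccc(OCC=C)cc2OCC=C)c1O | intermediate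
7 | morachalcone A | CC(C)=CCc1c(O)ccc(C(=O)/C=C/c2ccc(O)cc2O)c1O | intermediate
8 | (E)-1-[4-acetoxy-2-hydroxy-3-(3-methylbut-2-enyl)phenyl]-3-(2,4-diacetoxyphenyl)prop-2-en-1-one | CC(C)=CCc1c(OC(C)=O)ccc(C(=O)/C=C/c2ccc(OC(C)=O)cc2OC(C)=O)c1O | intermediate
9 | (E)-4-(4-hydroxyphenyl)but-3-en-2-one | CC(=O)/C=C/c1ccc(O)cc1 | starting material
10 | (E)-4-[4-(tert-butyldimethylsilyloxy)phenyl]but-3-en-2-one | CC(=O)/C=C/c1ccc(O[Si](C)(C)C(C)(C)C)cc1 | intermediate
11 | tert-butyldimethyl{4-[(1E)-3-methylbuta-1,3-dienyl]phenoxy}silane | C=C(C)/C=C/c1ccc(O[Si](C)(C)C(C)(C)C)cc1 | intermediate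
12 | exo adduct, (1R,5S,6R) ring D, free chelated OH on ring F, silyl ether on ring B | CC(C)=CCc1c(OC(C)=O)ccc(C(=O)[C@@H]2[C@@H](c3ccc(OC(C)=O)cc3OC(C)=O)CC(C)=C[C@H]2c2ccc(O[Si](C)(C)C(C)(C)C)cc2)c1O | intermediate
13 | tetraacetate of 12 (ring F OH acetylated), silyl ether on ring B | CC(C)=CCc1c(OC(C)=O)ccc(C(=O)[C@@H]2[C@@H](c3ccc(OC(C)=O)cc3OC(C)=O)CC(C)=C[C@H]2c2ccc(O[Si](C)(C)C(C)(C)C)cc2)c1OC(C)=O | intermediate
14 | 4-[(1R,5S,6R)-6-[2,4-diacetoxy-3-(3-methylbut-2-enyl)benzoyl]-5-(2,4-diacetoxyphenyl)-3-methylcyclohex-2-en-1-yl]phenol | CC(C)=CCc1c(OC(C)=O)ccc(C(=O)[C@@H]2[C@@H](c3ccc(OC(C)=O)cc3OC(C)=O)CC(C)=C[C@H]2c2ccc(O)cc2)c1OC(C)=O | intermediate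
15 | 7-hydroxychromone | O=c1ccoc2cc(O)ccc12 | starting material
16 | 7-acetoxychromone | CC(=O)Oc1ccc2c(=O)ccoc2c1 | intermediate
17 | (2R,3R)-7-acetoxy-2,3-epoxychroman-4-one | O=C1c2ccc(OC(C)=O)cc2O[C@H]2O[C@@H]12 | intermediate
18 | (2S,3R)-7-acetoxy-3-hydroxy-2-(aryloxy)chroman-4-one, aryl = ring B of 14 (2,3-trans O-aryl acetal) | CC(C)=CCc1c(OC(C)=O)ccc(C(=O)[C@@H]2[C@@H](c3ccc(OC(C)=O)cc3OC(C)=O)CC(C)=C[C@H]2c2ccc(O[C@H]3Oc4cc(OC(C)=O)ccc4C(=O)[C@@H]3O)cc2)c1OC(C)=O | intermediate
19 | pentaacetate of the target (free ring B OH and 3-OH), (2R,3R), (1R,5S,6R) | CC(C)=CCc1c(OC(C)=O)ccc(C(=O)[C@@H]2[C@@H](c3ccc(OC(C)=O)cc3OC(C)=O)CC(C)=C[C@H]2c2ccc(O)c([C@H]3Oc4cc(OC(C)=O)ccc4C(=O)[C@@H]3O)c2)c1OC(C)=O | intermediate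
20 | CNP0268637.1, (2R,3R)-2-{5-[(1R,5S,6R)-6-[2,4-dihydroxy-3-(3-methylbut-2-enyl)benzoyl]-5-(2,4-dihydroxyphenyl)-3-methylcyclohex-2-en-1-yl]-2-hydroxyphenyl}-3,7-dihydroxychroman-4-one | CC(C)=CCc1c(O)ccc(C(=O)[C@@H]2[C@@H](c3ccc(O)cc3O)CC(C)=C[C@H]2c2ccc(O)c([C@H]3Oc4cc(O)ccc4C(=O)[C@@H]3O)c2)c1O | target

**Step count and risks**

Total steps: 15. Longest linear sequence: 10 (steps 1, 2, 4, 5, 6, 9, 10, 11, 14, 15).

Step 14 (Proposed new method). Possible failures: the ring-opened cation may lose H3 and isomerise to a 3-hydroxychromone faster than it is captured, the sequence may stall at the O-aryl acetal, or the alkenes may trap the cation. Fallback with known reaction types, setting out from 14 and 16 and returning at 19. Ortho-iodination of 14 (N-iodosuccinimide, TsOH cat., MeCN, −20 °C) should give the 3-iodo-4-hydroxyphenyl compound F1. Miyaura borylation (bis(pinacolato)diboron, PdCl2[1,1'-bis(diphenylphosphino)ferrocene], KOAc, dioxane, 80 °C) should give the pinacol boronate F2. Rhodium-catalysed asymmetric 1,4-addition of F2 to 16 ([RhCl(C2H4)2]2, monovalent rhodium, with the chiral diene ligand enantiomer that gives 2S, substoichiometric K3PO4, dioxane/H2O) should give the (2S)-flavanone F3. Soft enolisation (Me3SiOSO2CF3, Et3N, CH2Cl2, 0 °C) should give the bis(trimethylsilyl) enol ether F4. Rubottom oxidation with dimethyldioxirane (one equivalent, acetone/CH2Cl2, −78 °C) should attack the enol ether face anti to the C2 aryl group and give the silyloxy epoxide F5, and HF·pyridine in the same flask should return 19.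

Step 13. Possible failures: poor facial discrimination on a double bond whose two ends differ only electronically (ring oxygen versus carbonyl), and opening of the epoxide during isolation. Fallback from 16 back to 19: epoxidise 16 with dimethyldioxirane in acetone without a chiral catalyst and use the crude racemate, that is 17 mixed with its enantiomer (2S,3S)-7-acetoxy-2,3-epoxychroman-4-one F6, directly in step 14. Enantiopure 14 should convert it into 19 and the (2S,3S)-flavanonol diastereomer F7, which differ throughout the ring A/C part and should be separable by chromatography.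

Step 9. Possible failures: a low exo/endo ratio or weak facial control. Fallback from 8 and 11 back to 12: run the cycloaddition without chiral ligand on silica-supported silver nanoparticles (zerovalent silver) in CH2Cl2 at 50 °C, isolate the racemic exo adduct (12 with its mirror image ent-12 F8), and resolve it by preparative chromatography on a chiral stationary phase.

**Further compounds**

F1 | step 14 | ortho-iodophenol from 14 (3-iodo-4-hydroxyphenyl ring B) | CC(C)=CCc1c(OC(C)=O)ccc(C(=O)[C@@H]2[C@@H](c3ccc(OC(C)=O)cc3OC(C)=O)CC(C)=C[C@H]2c2ccc(O)c(I)c2)c1OC(C)=O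
F2 | step 14 | pinacol boronate (ring B: 4-hydroxy-3-(4,4,5,5-tetramethyl-1,3,2-dioxaborolan-2-yl)phenyl) | CC(C)=CCc1c(OC(C)=O)ccc(C(=O)[C@@H]2[C@@H](c3ccc(OC(C)=O)cc3OC(C)=O)CC(C)=C[C@H]2c2ccc(O)c(B3OC(C)(C)C(C)(C)O3)c2)c1OC(C)=O
F3 | step 14 | (2S)-7-acetoxyflavanone, 3-deoxy analogue of 19 | CC(C)=CCc1c(OC(C)=O)ccc(C(=O)[C@@H]2[C@@H](c3ccc(OC(C)=O)cc3OC(C)=O)CC(C)=C[C@H]2c2ccc(O)c([C@H]3Oc4cc(OC(C)=O)ccc4C(=O)C3)c2)c1OC(C)=O
F4 | step 14 | bis(trimethylsilyl) derivative of F3 (aryl silyl ether and 4-silyloxy-2H-chromene) | CC(C)=CCc1c(OC(C)=O)ccc(C(=O)[C@@H]2[C@@H](c3ccc(OC(C)=O)cc3OC(C)=O)CC(C)=C[C@H]2c2ccc(O[Si](C)(C)C)c([C@H]3Oc4cc(OC(C)=O)ccc4C(O[Si](C)(C)C)=C3)c2)c1OC(C)=O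
F5 | step 14 | 3,4-epoxy-4-(trimethylsilyloxy)chroman from F4, oxirane anti to the C2 aryl group | CC(C)=CCc1c(OC(C)=O)ccc(C(=O)[C@@H]2[C@@H](c3ccc(OC(C)=O)cc3OC(C)=O)CC(C)=C[C@H]2c2ccc(O[Si](C)(C)C)c([C@H]3Oc4cc(OC(C)=O)ccc4[C@]4(O[Si](C)(C)C)O[C@H]34)c2)c1OC(C)=O
F6 | step 13 | (2S,3S)-7-acetoxy-2,3-epoxychroman-4-one (enantiomer of 17) | O=C1c2ccc(OC(C)=O)cc2O[C@@H]2O[C@H]12
F7 | step 13 | (2S,3S)-flavanonol diastereomer of 19 | CC(C)=CCc1c(OC(C)=O)ccc(C(=O)[C@@H]2[C@@H](c3ccc(OC(C)=O)cc3OC(C)=O)CC(C)=C[C@H]2c2ccc(O)c([C@@H]3Oc4cc(OC(C)=O)ccc4C(=O)[C@H]3O)c2)c1OC(C)=O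
F8 | step 9 | ent-12, (1S,5R,6S) exo adduct | CC(C)=CCc1c(OC(C)=O)ccc(C(=O)[C@H]2[C@H](c3ccc(OC(C)=O)cc3OC(C)=O)CC(C)=C[C@@H]2c2ccc(O[Si](C)(C)C(C)(C)C)cc2)c1O
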